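**Plan**
Retrosynthesis first takes the CH2OH group back to an ethyl ester and cuts the two C–Br bonds ortho to the hydroxyl (C2–Br and C6–Br, phenol carbon = C1), leaving ethyl 2-bromo-4-hydroxybenzoate.
The benzene ring is then opened across C2–C3 and C4–C5: oxygen at C1, the meta bromine at C3 and the one-carbon branch at C4 form the 1,3,4-pattern that a 2-silyloxybuta-1,3-diene and a 3-bromopropiolate give in a [4+2] cycloaddition.
Forward: bromination of the alkyne terminus of ethyl propiolate, Diels–Alder construction of the only ring, DDQ aromatisation with desilylation, double ortho-bromination, ester reduction.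
The target is achiral and has no stereocentre; the selectivity to be secured is the regiochemistry of the cycloaddition and of the brominations.

Key step: step 2

Assumption: 2-(trimethylsilyloxy)buta-1,3-diene, ethyl propiolate and all reagents are taken as purchasable.

**Step 1**
Reactants: 1 ethyl propiolate
Product: 2 ethyl 3-bromopropiolate (ethyl 3-bromoprop-2-ynoate)
Conditions: N-bromosuccinimide (1.1 equiv), AgNO3 (0.1 equiv), acetone, rt, dark; filtration, short-path distillation
Reagents that add atoms: N-bromosuccinimide, O=C1CCC(=O)N1Br
Why: Silver-catalysed electrophilic bromination of a terminal alkyne, in which AgNO3 reversibly forms the silver acetylide, N-bromosuccinimide brominates it at carbon, and the ester is untouched under these neutral conditions.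

**Step 2**
Reactants: 2 ethyl 3-bromopropiolate; 3 2-(trimethylsilyloxy)buta-1,3-diene
Product: 4 ethyl 2-bromo-4-(trimethylsilyloxy)cyclohexa-1,4-diene-1-carboxylate
Conditions: toluene, BHT (cat.), 100 °C, sealed tube, N2, diene in slight excess; volatiles removed under vacuum, crude adduct used directly
Reagents that add atoms: none
Why: A thermal, concerted but asynchronous normal-electron-demand Diels–Alder reaction between the electron-rich 2-silyloxydiene and the acceptor alkyne should form the C2–C3 and C4–C5 bonds of the future arene (phenol numbering) in one event, so the six-membered ring closes by intermolecular suprafacial [4+2] cycloaddition and not by a stepwise cyclisation. The closest known reaction types are the cycloadditions of 2-silyloxybuta-1,3-dienes with acetylenic esters and of 3-halopropiolates with dienes, both of which give 1,4-cyclohexadienes. The selectivity needed is regiochemical: the CH2 terminus next to the silyloxy-bearing carbon has the largest HOMO coefficient and joins the bromine-bearing β-carbon of the ynoate, which has the largest LUMO coefficient, so the ester ends para and the bromine meta to the oxygen-bearing carbon. No stereocentre is created, since every ring atom of the adduct is sp2 or CH2. One molecule of diene combines with one molecule of bromoalkyne and nothing is split off; a small surplus of the volatile diene and a radical inhibitor should keep polymerisation of the bromoalkyne from competing, and the adduct is not chromatographed because its silyl enol ether is sensitive to silica gel and moisture.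

**Step 3**
Reactants: 4 ethyl 2-bromo-4-(trimethylsilyloxy)cyclohexa-1,4-diene-1-carboxylate
Product: 6 ethyl 2-bromo-4-hydroxybenzoate, via ethyl 2-bromo-4-(trimethylsilyloxy)benzoate 5 (not isolated)
Conditions: DDQ (1.1 equiv), toluene, rt; filtration; then 1 M aq. HCl, THF, rt
Reagents that add atoms: none
Why: Dehydrogenative aromatisation of a 1,4-cyclohexadiene, in which DDQ abstracts hydride from a doubly allylic CH2 group and the silyloxy-stabilised cyclohexadienyl cation loses a proton (oxidation at the enol ether instead would give a dienone that tautomerises to the same phenol), the vinylic bromine cannot leave as HBr, and dilute acid then cleaves the labile aryl trimethylsilyl ether.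

**Step 4**
Reactants: 6 ethyl 2-bromo-4-hydroxybenzoate
Product: 8 ethyl 2,3,5-tribromo-4-hydroxybenzoate, via ethyl 2,5-dibromo-4-hydroxybenzoate 7 (not isolated)
Conditions: Br2 (2.2 equiv), AcOH, rt to 40 °C; aq. Na2S2O3 quench
Reagents that add atoms: bromine, BrBr
Why: Electrophilic aromatic bromination directed by the free hydroxyl, whose para position is blocked by the ester, so both bromines should enter ortho, first at the open C5 and then at C3 between OH and Br (the position that also brominates readily in 3-bromophenol), while the ester discourages ipso or further substitution.

**Step 5**
Reactants: 8 ethyl 2,3,5-tribromo-4-hydroxybenzoate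
Product: 10 2,3,6-tribromo-4-(hydroxymethyl)phenol, via 2,3,5-tribromo-4-hydroxybenzaldehyde 9 (not isolated)
Conditions: diisobutylaluminium hydride (iBu2AlH, 4 equiv), CH2Cl2, −78 to 0 °C; aq. potassium sodium tartrate (KNaC4H4O6), rt, near-neutral work-up
Reagents that add atoms: none
Why: Ester-to-primary-alcohol reduction with diisobutylaluminium hydride, in which the first equivalent converts the phenol into its aluminium phenoxide, two further hydrides reduce the ester through the aldehyde, and aryl C–Br bonds are inert to this reagent at or below 0 °C.

**Compound list**
1 | ethyl propiolate | CCOC(=O)C#C | starting material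
2 | ethyl 3-bromopropiolate | CCOC(=O)C#CBr | intermediate
3 | 2-(trimethylsilyloxy)buta-1,3-diene | C=CC(=C)O[Si](C)(C)C | starting material
4 | ethyl 2-bromo-4-(trimethylsilyloxy)cyclohexa-1,4-diene-1-carboxylate | CCOC(=O)C1=C(Br)CC(O[Si](C)(C)C)=CC1 | intermediate
5 | ethyl 2-bromo-4-(trimethylsilyloxy)benzoate | CCOC(=O)c1ccc(O[Si](C)(C)C)cc1Br | intermediate
6 | ethyl 2-bromo-4-hydroxybenzoate | CCOC(=O)c1ccc(O)cc1Br | intermediate
7 | ethyl 2,5-dibromo-4-hydroxybenzoate | CCOC(=O)c1cc(Br)c(O)cc1Br | intermediate
8 | ethyl 2,3,5-tribromo-4-hydroxybenzoate | CCOC(=O)c1cc(Br)c(O)c(Br)c1Br | intermediate
9 | 2,3,5-tribromo-4-hydroxybenzaldehyde | O=Cc1cc(Br)c(O)c(Br)c1Br | intermediate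
10 | 2,3,6-tribromo-4-(hydroxymethyl)phenol | OCc1cc(Br)c(O)c(Br)c1Br | target

Total step count: 5. Longest linear sequence: 5 steps (from ethyl propiolate 1).

**Steps most likely to fail**

Step 2 (cycloaddition). The moderately reactive 2-silyloxydiene may add too slowly, so that thermal decomposition or polymerisation of the bromoalkyne takes over, or the para orientation may erode. The fallback sets out from 2 and uses the more electron-rich trans-1-methoxy-3-(trimethylsilyloxy)buta-1,3-diene (purchased, SMILES CO/C=C/C(=C)O[Si](C)(C)C) in toluene at 60–80 °C. The same two ring bonds should form with the same orientation, giving racemic ethyl 2-bromo-6-methoxy-4-(trimethylsilyloxy)cyclohexa-1,4-diene-1-carboxylate F1. Dilute HCl in THF should then hydrolyse the silyl enol ether and eliminate methanol, and the dienone tautomerises to the phenol without any oxidant. The route is rejoined at 6, so this fallback replaces steps 2 and 3 together.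

Step 3 (aromatisation). The silyl enol ether may hydrolyse prematurely and the double bonds may migrate, followed by loss of hydrogen bromide in place of dehydrogenation; DDQ may also add to the enol ether instead of abstracting hydride. The fallback sets out from 4 and replaces hydride abstraction by halogenation–dehydrohalogenation. N-Bromosuccinimide (1 equiv) in THF at 0 °C should brominate the enol ether carbon to give racemic ethyl 2,5-dibromo-4-oxocyclohex-1-ene-1-carboxylate F2. Triethylamine in CH2Cl2 should then eliminate HBr across C5–C6, and the resulting cyclohexadienone tautomerises to the phenol. The route is rejoined at 6.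

Step 5 (reduction). Reduction may stall because the aluminium phenoxide formed first donates into the para ester, and forcing it with more hydride and warming risks reductive loss of an aryl bromine. The fallback sets out from 8 and changes the reductant class. Saponification with LiOH in aqueous THF at 50 °C, followed by acidification, should give 2,3,5-tribromo-4-hydroxybenzoic acid F3. BH3·THF in THF at 0 °C to rt, an electrophilic reductant that reduces carboxylic acids quickly and leaves aryl bromides alone, should then give the benzylic alcohol. The route is rejoined at 10.

**Further compounds**
F1 | step 2 | ethyl 2-bromo-6-methoxy-4-(trimethylsilyloxy)cyclohexa-1,4-diene-1-carboxylate (racemic) | CCOC(=O)C1=C(Br)CC(O[Si](C)(C)C)=CC1OC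
F2 | step 3 | ethyl 2,5-dibromo-4-oxocyclohex-1-ene-1-carboxylate (racemic) | CCOC(=O)C1=C(Br)CC(=O)C(Br)C1
F3 | step 5 | 2,3,5-tribromo-4-hydroxybenzoic acid | OC(=O)c1cc(Br)c(O)c(Br)c1Br
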